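**Retrosynthetic overview**

1. Ring numbering used here: C1 carries the acetoxy oxygen O1, C2 and C4 carry the hydroxyls, C6 carries the chain; chain carbons are C1′ (benzylic) to C15′. The target comes from bis-benzyl ether 9 by neutral hydrogenolysis, so the acetate stays on O1.
2. 9 comes from allylarene 7 and 1-iodododecane 8 by forming the C3′–C4′ bond through Ni–H anti-Markovnikov hydroalkylation. This one operation joins the C12 unit to the arene fragment and puts every heavy atom of the target in place.
3. The enabling feature is that O1 on C1 is ortho to the chain-bearing C6. A [3,3] shift therefore moves an allyl group from O1 to C6, its terminal sp2 carbon becomes exactly C3′, and the freed O1–H is the only hydroxyl available for acetylation.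
4. 7 comes from allyl ether 5 by aromatic Claisen rearrangement with acetylation in the same flask; 5 comes from phenol 4, made by Dakin-type oxidation of 2, which is the dibenzyl ether of 2,4-dihydroxybenzaldehyde 1.
5. No ring is formed: the benzene ring of 1 is carried through and only its substituents change.

Key step: step 5

Remark on the chemistry: the target has no stereocentre and no stereogenic double bond, so it is achiral and no stereocontrol is needed.

**Route**

Step 1
Reactants: 1 2,4-dihydroxybenzaldehyde
Product: 2 2,4-bis(benzyloxy)benzaldehyde
Conditions: BnBr, K2CO3, DMF, 70 °C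
Reagents that add atoms: benzyl bromide, BrCc1ccccc1
Why: Williamson etherification of both phenols, the warm carbonate/DMF medium also alkylating the hydrogen-bonded 2-OH while the aldehyde stays inert.

Step 2
Reactants: 2 2,4-bis(benzyloxy)benzaldehyde
Product: 4 2,4-bis(benzyloxy)phenol, via 2,4-bis(benzyloxy)phenyl formate 3 (not isolated)
Conditions: mCPBA, CH2Cl2, 0 °C to rt; then K2CO3 (cat.), MeOH, rt
Reagents that add atoms: mCPBA (3-chloroperoxybenzoic acid), OOC(=O)c1cccc(Cl)c1
Why: Baeyer–Villiger (Dakin-type) oxidation in which the electron-rich dialkoxyaryl group migrates to give formate 3, which mild methanolysis should cleave to the phenol without touching the benzyl ethers.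

Step 3
Reactants: 4 2,4-bis(benzyloxy)phenol
Product: 5 1-(allyloxy)-2,4-bis(benzyloxy)benzene
Conditions: allyl bromide, K2CO3, acetone, reflux
Reagents that add atoms: allyl bromide, C=CCBr
Why: Williamson O-allylation of the phenoxide, a polar aprotic medium favouring O- over C-alkylation.

Step 4
Reactants: 5 1-(allyloxy)-2,4-bis(benzyloxy)benzene
Product: 7 2-allyl-4,6-bis(benzyloxy)phenyl acetate, via 2-allyl-4,6-bis(benzyloxy)phenol 6 (not isolated)
Conditions: PhNEt2, 195 °C, Ar; cool to rt, then Ac2O, DMAP (cat.)
Reagents that add atoms: acetic anhydride, CC(=O)OC(C)=O
Why: Aromatic Claisen rearrangement, the [3,3] shift ending productively only at C6 (the sole hydrogen-bearing ortho position, C2 and C4 being blocked by OBn), followed by acetylation of the single free hydroxyl of air-sensitive phenol 6 before isolation, so that chain position and acetate position are fixed together.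

Step 5
Reactants: 7 2-allyl-4,6-bis(benzyloxy)phenyl acetate; 8 1-iodododecane
Product: 9 2,4-bis(benzyloxy)-6-pentadecylphenyl acetate
Conditions: NiBr2·diglyme (cat.), 4,4′-di-tert-butyl-2,2′-bipyridine (cat.), (EtO)2MeSiH, Na2CO3, DMA, rt
Reagents that add atoms: none
Why: A bipyridine-ligated Ni–H, formed from the Ni(I) halide and the silane, inserts the terminal alkene of 7 with nickel at the unsubstituted terminus (chain carbon C3′), the dodecyl radical generated from 8 by halogen-atom abstraction is captured by this primary alkyl–nickel species, and reductive elimination from Ni(III) forms the C3′–C4′ bond. The closest known reaction type is the nickel-hydride-catalysed anti-Markovnikov reductive hydroalkylation of unactivated terminal alkenes with primary alkyl iodides. No ring is closed and no stereocentre is created. The step needs linear regioselectivity without chain walking of nickel to the benzylic carbon C1′, and chemoselectivity for the C–I bond over the aryl C–O bonds; the monosubstituted alkene, an unhindered 4,4′-disubstituted bipyridine ligand, room temperature and the ortho-acetoxy group that crowds C1′ should secure the first, and the inertness of aryl acetate and benzyl ether C–O bonds towards nickel at room temperature the second. The sterically shielded, 2,6-disubstituted aryl acetate should also withstand the insoluble carbonate base, so the product already holds every heavy atom of the target in place.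

Step 6
Reactants: 9 2,4-bis(benzyloxy)-6-pentadecylphenyl acetate
Product: 10 2,4-dihydroxy-6-pentadecylphenyl acetate (target)
Conditions: H2 (1 atm), 10% Pd/C, EtOAc, rt
Reagents that add atoms: none
Why: Heterogeneous hydrogenolysis of the two aryl benzyl ethers under neutral, aprotic conditions, to which the saturated chain and the aryl acetate are inert, the absence of base being meant to keep the acetyl group on O1.

**Compound list**

1 | 2,4-dihydroxybenzaldehyde | O=Cc1ccc(O)cc1O | starting material
2 | 2,4-bis(benzyloxy)benzaldehyde | O=Cc1ccc(OCc2ccccc2)cc1OCc1ccccc1 | intermediate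
3 | 2,4-bis(benzyloxy)phenyl formate (not isolated) | O=COc1ccc(OCc2ccccc2)cc1OCc1ccccc1 | intermediate
4 | 2,4-bis(benzyloxy)phenol | Oc1ccc(OCc2ccccc2)cc1OCc1ccccc1 | intermediate
5 | 1-(allyloxy)-2,4-bis(benzyloxy)benzene | C=CCOc1ccc(OCc2ccccc2)cc1OCc1ccccc1 | intermediate
6 | 2-allyl-4,6-bis(benzyloxy)phenol (not isolated; OH at C1, allyl at C6, OBn at C2 and C4) | C=CCc1cc(OCc2ccccc2)cc(OCc2ccccc2)c1O | intermediate
7 | 2-allyl-4,6-bis(benzyloxy)phenyl acetate | C=CCc1cc(OCc2ccccc2)cc(OCc2ccccc2)c1OC(C)=O | intermediate
8 | 1-iodododecane | CCCCCCCCCCCCI | starting material
9 | 2,4-bis(benzyloxy)-6-pentadecylphenyl acetate | CCCCCCCCCCCCCCCc1cc(OCc2ccccc2)cc(OCc2ccccc2)c1OC(C)=O | intermediate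
10 | 2,4-dihydroxy-6-pentadecylphenyl acetate (CID10091080) | CCCCCCCCCCCCCCCc1cc(O)cc(O)c1OC(C)=O | target

**Step count and risks**

Total step count: 6. Longest linear sequence: 6 steps (1 to 10); 1-iodododecane 8 is bought.

Steps most likely to fail:

1. Step 5. What may go wrong: nickel hydride may walk along the chain to the benzylic position before the C–C bond forms, giving branched or conjugated-alkene products. Simple alkene reduction, iodide homocoupling, or partial loss of the acetate are further possibilities. Fallback: setting out from 7, hydroboration with 9-BBN-H (THF, rt) should place boron only at the terminal carbon and give 2,4-bis(benzyloxy)-6-[3-(9-borabicyclo[3.3.1]nonan-9-yl)propyl]phenyl acetate F1. This is coupled in the same flask with 1-bromododecane by alkyl–alkyl Suzuki–Miyaura coupling (Pd(OAc)2, PCy3, K3PO4·H2O, THF, rt) and comes back to the route at 9. Regiochemistry is then fixed by the hydroboration and no metal hydride capable of chain walking is present.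

2. Step 4. What may go wrong: thermal degradation at the rearrangement temperature (benzyl loss or migration, cyclisation of the ortho-allylphenol onto its alkene) or air oxidation of the electron-rich phenol before it is acetylated. Fallback: setting out from 4, iodination ortho to the hydroxyl under phenoxide control (I2, morpholine, CH2Cl2, 0 °C) should give 2,4-bis(benzyloxy)-6-iodophenol F2. Acetylation (Ac2O, pyridine, rt) gives 2,4-bis(benzyloxy)-6-iodophenyl acetate F3, and Stille allylation (allyltributylstannane, Pd(PPh3)4 cat., toluene, 100 °C) comes back to the route at 7. The C6–C1′ bond is then made by cross-coupling instead of a sigmatropic shift.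

3. Step 6. What may go wrong: migration of the acetyl group from O1 to the newly freed neighbouring hydroxyl on O2, or loss of the acetate, on the catalyst or during isolation. Fallback: setting out from 9, non-reductive Lewis-acid debenzylation with BCl3 and pentamethylbenzene as cation scavenger (CH2Cl2, −78 °C, acidic quench) should remove both benzyl groups at low temperature without any basic or metal surface and comes back to the route at 10.

**Further compounds**

F1 | step 5 | 2,4-bis(benzyloxy)-6-[3-(9-borabicyclo[3.3.1]nonan-9-yl)propyl]phenyl acetate | CC(=O)Oc1c(CCCB2C3CCCC2CCC3)cc(OCc2ccccc2)cc1OCc1ccccc1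
F2 | step 4 | 2,4-bis(benzyloxy)-6-iodophenol | Oc1c(I)cc(OCc2ccccc2)cc1OCc1ccccc1
F3 | step 4 | 2,4-bis(benzyloxy)-6-iodophenyl acetate | CC(=O)Oc1c(I)cc(OCc2ccccc2)cc1OCc1ccccc1
F0 | step 6 | none | none
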